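**Plan**
1. Cuts, in retrosynthetic order: the two O–benzyl bonds and the C3=C4 unsaturation of ring B (one hydrogenation); then C8a–O1 and C2–C3 of the ring B pyran together. After that come the C4a–C4 vinyl bond (Suzuki–Miyaura), the ring B C6–CH2 chain bond (Heck), the carbinol C–C bond at ring A C6, and the ring A pyran (propargyl Claisen).
2. Enabling feature: in ring B, O1 sits on C8a para to the C6 alkyl chain and carries the gem-dimethyl carbon C2. O1–C2Me2 is therefore an aryloxy dimethyl carbenium ion, the species a cumyl peroxide gives when its aryl group shifts from carbon to oxygen. C3–C4 map onto an ortho vinyl group that can trap this ion.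
3. Forward order: the ring A pyran closes first (steps 1–4), the three-carbon chain is joined by Heck–isomerisation (step 7), the ring B pyran closes in step 10, and one hydrogenation finishes the synthesis.
4. Stereochemistry: none has to be set.

Key step: step 10

Remark: the target SMILES holds no stereocentre and no stereogenic double bond, so the compound is achiral. The only stereocentre made on the way (the carbinol carbon of step 5) is carried as the racemate and erased in step 7.

**Step 1**
Reactants: 1 2,4,6-trihydroxybenzaldehyde; 2 2-methylbut-3-yn-2-ol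
Product: 4 2,6-dihydroxy-4-[(2-methylbut-3-yn-2-yl)oxy]benzaldehyde, via 2-methylbut-3-yn-2-yl trifluoroacetate 3 (not isolated)
Conditions: 2, (CF3CO)2O, DBU, MeCN, −5 °C; then 1 (1.2 equiv), DBU, CuCl2·2H2O (cat.), MeCN, −5 → 0 °C
Reagents that add atoms: none
Why: Copper-catalysed propargylic etherification of a phenol (through a copper allenylidene) is the standard entry to aryl 1,1-dimethylpropargyl ethers, and the 4-OH, which is the most acidic and the only one not crowded by the formyl group, should react first when the electrophile is limiting.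

**Step 2**
Reactants: 4 2,6-dihydroxy-4-[(2-methylbut-3-yn-2-yl)oxy]benzaldehyde
Product: 5 2,6-bis(benzyloxy)-4-[(2-methylbut-3-yn-2-yl)oxy]benzaldehyde
Conditions: BnBr (2.4 equiv), K2CO3, DMF, 50 °C
Reagents that add atoms: benzyl bromide, BrCc1ccccc1
Why: Williamson etherification caps both phenols next to the formyl group, so that only the ether oxygen can later close the pyran, and the tertiary propargyl ether is inert to carbonate well below its rearrangement temperature.

**Step 3**
Reactants: 5 2,6-bis(benzyloxy)-4-[(2-methylbut-3-yn-2-yl)oxy]benzaldehyde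
Product: 7 5,7-bis(benzyloxy)-2,2-dimethyl-2H-chromene-6-carbaldehyde, via allenylphenol 6 (not isolated)
Conditions: PhNEt2, 190 °C
Reagents that add atoms: none
Why: Aromatic propargyl Claisen rearrangement to either of the two equivalent ortho carbons, followed by 1,5-hydrogen shift and oxa-6π electrocyclisation, is the classical 2,2-dimethylchromene synthesis, and it places O1 para to the formyl carbon without ambiguity because the liberated phenol is the only free OH.

**Step 4**
Reactants: 7 5,7-bis(benzyloxy)-2,2-dimethyl-2H-chromene-6-carbaldehyde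
Product: 8 5,7-bis(benzyloxy)-2,2-dimethylchroman-6-carbaldehyde
Conditions: H2 (1 atm), 10% Pd/C, Ph2S (cat.), EtOAc, rt
Reagents that add atoms: none
Why: Catalytic hydrogenation over sulfide-poisoned palladium saturates the cis-disubstituted C3=C4 alkene while the poison suppresses benzyl ether hydrogenolysis and aryl aldehyde reduction, which removes an acid-sensitive electron-rich styrene from ring A before the peroxide chemistry.

**Step 5**
Reactants: 8 5,7-bis(benzyloxy)-2,2-dimethylchroman-6-carbaldehyde; 9 vinylmagnesium bromide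
Product: 10 rac-1-[5,7-bis(benzyloxy)-2,2-dimethylchroman-6-yl]prop-2-en-1-ol
Conditions: THF, −78 → 0 °C; aq NH4Cl; used without chromatography
Reagents that add atoms: none
Why: Grignard 1,2-addition to the hindered, non-enolisable aldehyde gives the aryl vinyl carbinol as a racemate, which is acceptable because this stereocentre disappears in step 7.

**Step 6**
Reactants: 11 methyl 2-bromo-4-iodobenzoate
Product: 13 2-(2-bromo-4-iodophenyl)propan-2-ol, via 2-bromo-4-iodoacetophenone 12 (not isolated)
Conditions: MeMgBr (3 equiv), THF, 0 °C → rt; aq NH4Cl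
Reagents that add atoms: methylmagnesium bromide, C[Mg]Br
Why: Double Grignard addition to a benzoate ester gives the cumyl alcohol, and methylmagnesium bromide is too poor a halogen–metal exchange reagent to disturb the aryl iodide or bromide at this temperature.

**Step 7**
Reactants: 10 rac-1-[5,7-bis(benzyloxy)-2,2-dimethylchroman-6-yl]prop-2-en-1-ol; 13 2-(2-bromo-4-iodophenyl)propan-2-ol
Product: 15 1-[5,7-bis(benzyloxy)-2,2-dimethylchroman-6-yl]-3-[3-bromo-4-(2-hydroxypropan-2-yl)phenyl]propan-1-one, via enol 14 (not isolated)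
Conditions: Pd(OAc)2 (5 mol %), n-Bu4NCl, NaHCO3, DMF, 50 °C
Reagents that add atoms: none
Why: Heck arylation of a secondary allylic alcohol under ligand-free phase-transfer conditions puts the aryl group on the terminal carbon, β-hydride elimination toward the carbinol carbon gives the enol and hence the saturated ketone (Heck–isomerisation), and the C–I bond undergoes oxidative addition far faster than the hindered ortho C–Br bond.

**Step 8**
Reactants: 15 1-[5,7-bis(benzyloxy)-2,2-dimethylchroman-6-yl]-3-[3-bromo-4-(2-hydroxypropan-2-yl)phenyl]propan-1-one; 16 vinylboronic acid pinacol ester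
Product: 17 1-[5,7-bis(benzyloxy)-2,2-dimethylchroman-6-yl]-3-[3-ethenyl-4-(2-hydroxypropan-2-yl)phenyl]propan-1-one
Conditions: Pd(dppf)Cl2 (5 mol %), K2CO3, 1,4-dioxane/H2O, 80 °C
Reagents that add atoms: none
Why: Suzuki–Miyaura vinylation of the aryl bromide installs the future C3–C4 unit ortho to the cumyl carbon under basic conditions that leave the tertiary alcohol, the ketone and the benzyl ethers untouched.

**Step 9**
Reactants: 17 1-[5,7-bis(benzyloxy)-2,2-dimethylchroman-6-yl]-3-[3-ethenyl-4-(2-hydroxypropan-2-yl)phenyl]propan-1-one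
Product: 18 1-[5,7-bis(benzyloxy)-2,2-dimethylchroman-6-yl]-3-[3-ethenyl-4-(2-hydroperoxypropan-2-yl)phenyl]propan-1-one
Conditions: H2O2 (50% aq, 20 equiv), H2SO4 (cat.), Et2O, 0 °C; washed free of H2O2
Reagents that add atoms: hydrogen peroxide, OO
Why: Acid-catalysed SN1 perhydrolysis of a tertiary benzylic alcohol is the standard laboratory route to cumyl hydroperoxides, the large excess of the α-effect nucleophile should intercept the cumyl cation before the vinyl group or proton loss can, and the doubly ortho-substituted ketone is too hindered to form a perketal.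

**Step 10**
Reactants: 18 1-[5,7-bis(benzyloxy)-2,2-dimethylchroman-6-yl]-3-[3-ethenyl-4-(2-hydroperoxypropan-2-yl)phenyl]propan-1-one
Product: 21 1-[5,7-bis(benzyloxy)-2,2-dimethylchroman-6-yl]-3-(2,2-dimethyl-2H-chromen-6-yl)propan-1-one, via peroxy trifluoroacetate 19 (not isolated), via oxocarbenium trifluoroacetate 20 (not isolated)
Conditions: (CF3CO)2O (1.2 equiv), 4 Å MS, CH2Cl2 (0.005 M), −78 → 0 °C; aq NaHCO3
Reagents that add atoms: none
Why: Proposed new method: trifluoroacetylation of the distal peroxide oxygen of 18 gives perester 19, whose O–O bond ionises with concerted 1,2-shift of the aryl group from the cumyl carbon to the proximal oxygen (Criegee variant of the Hock rearrangement), which makes the C8a–O1 bond and the aryloxy-stabilised dimethyl carbenium ion 20 without setting water free. The terminal carbon of the ortho vinyl group then adds to the cationic C2 in a 6-endo-trig Prins-type closure of the ring B pyran (C2–C3 bond), the charge arriving at benzylic C4 where the ortho oxygen O1 supports it, and loss of a C3 proton gives the 2H-chromene 21. The closest known reaction types are the Hock and Criegee rearrangements of cumyl peroxides, the capture of the derived oxocarbenium ions by external carbon π-nucleophiles and oxonia-Prins cyclisations, but their merger with a tethered styrene into a chromene synthesis has not been shown. No stereocentre is formed, so no facial control is required. Aryl must migrate in preference to methyl, which the far higher migratory aptitude of a para-alkyl aryl group secures, and ring closure must beat external capture, which the ortho placement of the alkene, high dilution and the absence of water favour; collapse of 20 with trifluoroacetate or proton loss to the isopropenyl ether is reversible in the trifluoroacetic acid formed and leads back to 20. In ring A the ketone is shielded by two ortho benzyloxy groups, the only free arene position C8 is deactivated by the acyl group and the pyran is already saturated, so no second π-nucleophile competes.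

**Step 11**
Reactants: 21 1-[5,7-bis(benzyloxy)-2,2-dimethylchroman-6-yl]-3-(2,2-dimethyl-2H-chromen-6-yl)propan-1-one
Product: 22 1-(5,7-dihydroxy-2,2-dimethylchroman-6-yl)-3-(2,2-dimethylchroman-6-yl)propan-1-one (CNP0080574.0)
Conditions: H2 (1 atm), 10% Pd/C, EtOAc/EtOH, rt
Reagents that add atoms: none
Why: Catalytic hydrogenation saturates the chromene C3=C4 bond and hydrogenolyses both aryl benzyl ethers in one operation, while the hindered aryl ketone, hydrogen-bonded once the phenols are free, resists reduction at atmospheric pressure.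

**Compound list**
1 | 2,4,6-trihydroxybenzaldehyde | O=Cc1c(O)cc(O)cc1O | starting material
2 | 2-methylbut-3-yn-2-ol | CC(C)(O)C#C | starting material
3 | 2-methylbut-3-yn-2-yl trifluoroacetate | C#CC(C)(C)OC(=O)C(F)(F)F | intermediate
4 | 2,6-dihydroxy-4-[(2-methylbut-3-yn-2-yl)oxy]benzaldehyde | O=Cc1c(O)cc(OC(C)(C)C#C)cc1O | intermediate
5 | 2,6-bis(benzyloxy)-4-[(2-methylbut-3-yn-2-yl)oxy]benzaldehyde | O=Cc1c(OCc2ccccc2)cc(OC(C)(C)C#C)cc1OCc1ccccc1 | intermediate
6 | 2,6-bis(benzyloxy)-4-hydroxy-3-(3-methylbuta-1,2-dien-1-yl)benzaldehyde (allenylphenol) | O=Cc1c(OCc2ccccc2)cc(O)c(C=C=C(C)C)c1OCc1ccccc1 | intermediate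
7 | 5,7-bis(benzyloxy)-2,2-dimethyl-2H-chromene-6-carbaldehyde | O=Cc1c(OCc2ccccc2)cc2OC(C)(C)C=Cc2c1OCc1ccccc1 | intermediate
8 | 5,7-bis(benzyloxy)-2,2-dimethylchroman-6-carbaldehyde | O=Cc1c(OCc2ccccc2)cc2OC(C)(C)CCc2c1OCc1ccccc1 | intermediate
9 | vinylmagnesium bromide | C=C[Mg]Br | starting material
10 | rac-1-[5,7-bis(benzyloxy)-2,2-dimethylchroman-6-yl]prop-2-en-1-ol | C=CC(O)c1c(OCc2ccccc2)cc2OC(C)(C)CCc2c1OCc1ccccc1 | intermediate
11 | methyl 2-bromo-4-iodobenzoate | COC(=O)c1ccc(I)cc1Br | starting material
12 | 1-(2-bromo-4-iodophenyl)ethan-1-one (2-bromo-4-iodoacetophenone) | CC(=O)c1ccc(I)cc1Br | intermediate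
13 | 2-(2-bromo-4-iodophenyl)propan-2-ol | CC(C)(O)c1ccc(I)cc1Br | intermediate
14 | 1-[5,7-bis(benzyloxy)-2,2-dimethylchroman-6-yl]-3-[3-bromo-4-(2-hydroxypropan-2-yl)phenyl]prop-1-en-1-ol (enol, geometry not defined) | OC(=CCc1ccc(C(C)(C)O)c(Br)c1)c1c(OCc2ccccc2)cc2OC(C)(C)CCc2c1OCc1ccccc1 | intermediate
15 | 1-[5,7-bis(benzyloxy)-2,2-dimethylchroman-6-yl]-3-[3-bromo-4-(2-hydroxypropan-2-yl)phenyl]propan-1-one | CC(C)(O)c1ccc(CCC(=O)c2c(OCc3ccccc3)cc3OC(C)(C)CCc3c2OCc2ccccc2)cc1Br | intermediate
16 | vinylboronic acid pinacol ester (2-ethenyl-4,4,5,5-tetramethyl-1,3,2-dioxaborolane) | C=CB1OC(C)(C)C(C)(C)O1 | starting material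
17 | 1-[5,7-bis(benzyloxy)-2,2-dimethylchroman-6-yl]-3-[3-ethenyl-4-(2-hydroxypropan-2-yl)phenyl]propan-1-one | CC(C)(O)c1ccc(CCC(=O)c2c(OCc3ccccc3)cc3OC(C)(C)CCc3c2OCc2ccccc2)cc1C=C | intermediate
18 | 1-[5,7-bis(benzyloxy)-2,2-dimethylchroman-6-yl]-3-[3-ethenyl-4-(2-hydroperoxypropan-2-yl)phenyl]propan-1-one | OOC(C)(C)c1ccc(CCC(=O)c2c(OCc3ccccc3)cc3OC(C)(C)CCc3c2OCc2ccccc2)cc1C=C | intermediate
19 | O-trifluoroacetyl derivative of 18 (cumyl peroxy trifluoroacetate) | O=C(OOC(C)(C)c1ccc(CCC(=O)c2c(OCc3ccccc3)cc3OC(C)(C)CCc3c2OCc2ccccc2)cc1C=C)C(F)(F)F | intermediate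
20 | aryl(propan-2-ylidene)oxonium trifluoroacetate (aryl = 4-[3-(5,7-bis(benzyloxy)-2,2-dimethylchroman-6-yl)-3-oxopropyl]-2-ethenylphenyl) | CC(C)=[O+]c1ccc(CCC(=O)c2c(OCc3ccccc3)cc3OC(C)(C)CCc3c2OCc2ccccc2)cc1C=C.[O-]C(=O)C(F)(F)F | intermediate
21 | 1-[5,7-bis(benzyloxy)-2,2-dimethylchroman-6-yl]-3-(2,2-dimethyl-2H-chromen-6-yl)propan-1-one | CC1(C)C=Cc2cc(CCC(=O)c3c(OCc4ccccc4)cc4OC(C)(C)CCc4c3OCc3ccccc3)ccc2O1 | intermediate
22 | 1-(5,7-dihydroxy-2,2-dimethylchroman-6-yl)-3-(2,2-dimethylchroman-6-yl)propan-1-one | CC1(C)CCc2cc(CCC(=O)c3c(O)cc4c(c3O)CCC(C)(C)O4)ccc2O1 | target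

**Totals**
Total step count: 11. Longest linear sequence: 10 (steps 1–5 and 7–11); step 6 is the only side branch.

**Steps most likely to fail**

Step 10. External capture of the oxocarbenium ion followed by fragmentation, or acid-induced oligomerisation of the styrene, may outrun the ring closure.
- The fallback uses known chemistry and sets out from 18.
- A conventional Hock cleavage (cat. H2SO4, aqueous acetone, rt) should give the vinylphenol 1-[5,7-bis(benzyloxy)-2,2-dimethylchroman-6-yl]-3-(3-ethenyl-4-hydroxyphenyl)propan-1-one F1.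
- Palladium(0)-catalysed O-allylation with tert-butyl 2-methylbut-3-en-2-yl carbonate should give its 1,1-dimethylallyl ether F2.
- Ring-closing metathesis of the two terminal alkenes (second-generation Grubbs catalyst, CH2Cl2, 40 °C) closes C3=C4 and comes back to the route at 21.

Step 9. The acid needed to ionise the alcohol may also cause several side processes. These are cyclisation of the cumyl cation onto the neighbouring vinyl group, addition of the OH or OOH group across the protonated styrene, dehydration, and premature aryl migration.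
- The fallback sets out from 15, which holds no alkene, so the cation is never generated next to one.
- The same perhydrolysis should give the bromo hydroperoxide F3.
- 2-Methoxypropene with PPTS masks it as the 2-methoxyprop-2-yl peroxyketal F4, a class of protected hydroperoxide that tolerates palladium(0) cross-coupling.
- Suzuki–Miyaura vinylation with 16 gives the vinyl peroxyketal F5.
- AcOH/THF/H2O at rt, far milder than alcohol ionisation, frees the hydroperoxide and comes back to the route at 18.

Step 1. Site selectivity among the three phenols may be poor, and over-alkylation may consume the mono-ether.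
- The fallback sets out from 1 and replaces intrinsic selectivity by protecting-group control.
- Peracetylation (Ac2O, pyridine) gives 2-formylbenzene-1,3,5-triyl triacetate F6.
- Thiolysis (PhSH, imidazole, NMP, 0 °C) should remove only the unhindered acetate para to the carbonyl group, the selectivity familiar from peracetylated flavonoids. This gives 2-formyl-5-hydroxy-1,3-phenylene diacetate F7, which has a single free phenol.
- Copper-catalysed etherification with 3 gives 2-formyl-5-[(2-methylbut-3-yn-2-yl)oxy]-1,3-phenylene diacetate F8.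
- Methanolysis (K2CO3, MeOH, 0 °C) comes back to the route at 4.

**Further compounds**
F1 | step 10 | 1-[5,7-bis(benzyloxy)-2,2-dimethylchroman-6-yl]-3-(3-ethenyl-4-hydroxyphenyl)propan-1-one | Oc1ccc(CCC(=O)c2c(OCc3ccccc3)cc3OC(C)(C)CCc3c2OCc2ccccc2)cc1C=C
F2 | step 10 | 1-[5,7-bis(benzyloxy)-2,2-dimethylchroman-6-yl]-3-{3-ethenyl-4-[(2-methylbut-3-en-2-yl)oxy]phenyl}propan-1-one | C=CC(C)(C)Oc1ccc(CCC(=O)c2c(OCc3ccccc3)cc3OC(C)(C)CCc3c2OCc2ccccc2)cc1C=C
F3 | step 9 | 1-[5,7-bis(benzyloxy)-2,2-dimethylchroman-6-yl]-3-[3-bromo-4-(2-hydroperoxypropan-2-yl)phenyl]propan-1-one | OOC(C)(C)c1ccc(CCC(=O)c2c(OCc3ccccc3)cc3OC(C)(C)CCc3c2OCc2ccccc2)cc1Br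
F4 | step 9 | 2-methoxyprop-2-yl peroxyketal of F3 | COC(C)(C)OOC(C)(C)c1ccc(CCC(=O)c2c(OCc3ccccc3)cc3OC(C)(C)CCc3c2OCc2ccccc2)cc1Br
F5 | step 9 | 2-methoxyprop-2-yl peroxyketal of 18 | COC(C)(C)OOC(C)(C)c1ccc(CCC(=O)c2c(OCc3ccccc3)cc3OC(C)(C)CCc3c2OCc2ccccc2)cc1C=C
F6 | step 1 | 2-formylbenzene-1,3,5-triyl triacetate | CC(=O)Oc1cc(OC(C)=O)c(C=O)c(OC(C)=O)c1
F7 | step 1 | 2-formyl-5-hydroxy-1,3-phenylene diacetate | CC(=O)Oc1cc(O)cc(OC(C)=O)c1C=O
F8 | step 1 | 2-formyl-5-[(2-methylbut-3-yn-2-yl)oxy]-1,3-phenylene diacetate | CC(=O)Oc1cc(OC(C)(C)C#C)cc(OC(C)=O)c1C=O
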